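**Retrosynthetic overview**

1. Target 24 ← bicyclic trione 21 by regioselective enol-ether formation at the C2 oxygen and benzoylation of the vinylic C3.
2. 21 ← acyclic keto malonate 19 by one base-mediated double Claisen condensation: C1–C9 closes ring B (cyclohexanone), then C3–C4 closes ring A.
3. Enabling feature: ring A (C1–C2–C3–C4–C5–C9) is a cyclohexane-1,3,5-trione in which C5 carries both C4 and C9 (a 2,2-disubstituted malonyl unit) and the C2 ketone has two enolisable α-carbons, C1 and C3; the C8–C7–C6 chain ties C1 to C5, so C1–C9 closure is a six-membered Dieckmann reaction.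
4. 19 ← dimethyl malonate 17 + iodo ketone 16 + (S)-lavandulyl triflate 7 (from an Evans deconjugative alkylation).
5. 16 ← 3,3-dimethylglutaric anhydride 8 by Evans prenylation (sets C7), lactonisation, lactone prenylation and MeLi opening.

Key step: step 14

Remark on numbering and one assumption: atoms are numbered as in the acylphloroglucinol family (C1 = prenylated bridgehead next to C8(CH3)2, C2 = C–OMe, C3 = C–benzoyl, C4 = enone C=O, C5 = lavandulylated bridgehead, C9 = bridging C=O). Ring A = C1–C2–C3–C4–C5–C9 and ring B = C1–C8–C7–C6–C5–C9. The stereocentre α to the carbonyl in 14–19 (future C1) is carried as a mixture of epimers, because it is enolised in step 14.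

**Route**

Step 1
Reactants: 1 (4S)-4-benzyloxazolidin-2-one; 2 3-methylbut-2-enoyl chloride
Product: 3 (4S)-4-benzyl-3-(3-methylbut-2-enoyl)oxazolidin-2-one
Conditions: n-BuLi, THF, −78 °C; then 2, −78 → 0 °C
Reagents that add atoms: none
Why: N-acylation of the lithiated oxazolidinone by an acid chloride is the standard attachment of an Evans auxiliary and creates no stereocentre.

Step 2
Reactants: 3; 4 1-bromo-3-methylbut-2-ene (prenyl bromide)
Product: 5 (4S)-4-benzyl-3-[(2S)-5-methyl-2-(prop-1-en-2-yl)hex-4-enoyl]oxazolidin-2-one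
Conditions: NaN(SiMe3)2, THF, −78 °C; then 4, −78 → −40 °C
Reagents that add atoms: none
Why: γ-deprotonation gives the chelated sodium (Z)-dienolate, which is alkylated at the α-carbon on the face opposite the benzyl group (deconjugative Evans alkylation), and this should set the (2S) lavandulyl stereocentre.

Step 3
Reactants: 5
Product: 6 (S)-lavandulol, (2S)-5-methyl-2-(prop-1-en-2-yl)hex-4-en-1-ol
Conditions: LiBH4, MeOH (1 equiv), Et2O, 0 °C
Reagents that add atoms: none
Why: reductive cleavage of the N-acyl oxazolidinone with LiBH4 should give the primary alcohol without touching the alkenes or the α-stereocentre and returns auxiliary 1.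

Step 4
Reactants: 6
Product: 7 (S)-lavandulyl triflate, (2S)-5-methyl-2-(prop-1-en-2-yl)hex-4-en-1-yl trifluoromethanesulfonate
Conditions: Tf2O, 2,6-lutidine, CH2Cl2, −78 °C; cold work-up, used at once
Reagents that add atoms: triflic anhydride, O=S(=O)(OS(=O)(=O)C(F)(F)F)C(F)(F)F
Why: O-sulfonylation of a primary alcohol at low temperature should give the triflate, which is needed because a β-branched lavandulyl halide would react too slowly and eliminate in step 13.

Step 5
Reactants: 8 3,3-dimethylglutaric anhydride
Product: 9 5-methoxy-3,3-dimethyl-5-oxopentanoic acid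
Conditions: MeOH, reflux
Reagents that add atoms: methanol, CO
Why: methanolysis of the symmetrical anhydride can give only one half-ester.

Step 6
Reactants: 9; 1 (4S)-4-benzyloxazolidin-2-one
Product: 10 methyl 5-[(4S)-4-benzyl-2-oxooxazolidin-3-yl]-3,3-dimethyl-5-oxopentanoate
Conditions: pivaloyl chloride, Et3N, THF, −20 °C; then 1, LiCl, room temperature
Reagents that add atoms: none
Why: the mixed pivalic anhydride of 9 acylates the oxazolidinone at the less hindered carbonyl (standard one-pot imide formation).

Step 7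
Reactants: 10; 4 prenyl bromide
Product: 11 methyl (4S)-5-[(4S)-4-benzyl-2-oxooxazolidin-3-yl]-3,3-dimethyl-4-(3-methylbut-2-en-1-yl)-5-oxopentanoate
Conditions: NaN(SiMe3)2, THF, −78 °C; then 4, −78 → −30 °C
Reagents that add atoms: none
Why: the imide is enolised in preference to the methyl ester, and the chelated (Z)-enolate is prenylated anti to the benzyl group (Evans alkylation), which should set the future C7 stereocentre.

Step 8
Reactants: 11
Product: 13 (5S)-4,4-dimethyl-5-(3-methylbut-2-en-1-yl)oxan-2-one, via hydroxy ester 12 (not isolated)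
Conditions: NaBH4, THF–H2O, 0 °C → room temperature; then pyridinium p-toluenesulfonate (cat.), toluene, 60 °C
Reagents that add atoms: none
Why: NaBH4 in wet THF reduces the activated imide but not the methyl ester, and the resulting δ-hydroxy ester lactonises readily because of the gem-dimethyl group; the stereocentre is not enolisable under these conditions.

Step 9
Reactants: 13; 4 prenyl bromide
Product: 14 (5S)-4,4-dimethyl-3,5-bis(3-methylbut-2-en-1-yl)oxan-2-one (both C3 epimers)
Conditions: LiN(iPr)2, THF, −78 °C; then 4, DMPU, −78 → −20 °C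
Reagents that add atoms: none
Why: alkylation of the lactone enolate places the prenyl group unambiguously on the future C1, and the configuration of this centre is irrelevant.

Step 10
Reactants: 14
Product: 15 (5S)-5-(hydroxymethyl)-4,4,8-trimethyl-3-(3-methylbut-2-en-1-yl)non-7-en-2-one (in equilibrium with its cyclic hemiketal)
Conditions: MeLi (1.05 equiv), THF, −78 °C; NH4Cl quench at −78 °C
Reagents that add atoms: methyllithium, [Li]C
Why: mono-addition of MeLi to a δ-lactone stops at the lithium hemiketal at −78 °C, which should collapse to the methyl ketone only on quenching.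

Step 11
Reactants: 15
Product: 16 (5S)-5-(iodomethyl)-4,4,8-trimethyl-3-(3-methylbut-2-en-1-yl)non-7-en-2-one
Conditions: I2, PPh3, imidazole, CH2Cl2, 0 °C → room temperature
Reagents that add atoms: iodine, II
Why: the Appel reaction converts the primary alcohol of the open-chain tautomer into the iodide under buffered conditions that should leave the ketone and the alkenes alone.

Step 12
Reactants: 16; 17 dimethyl malonate
Product: 18 dimethyl 2-[(2R)-3,3-dimethyl-2,4-bis(3-methylbut-2-en-1-yl)-5-oxohexyl]propanedioate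
Conditions: NaH (1 equiv with respect to 17), 17 (3 equiv), DMF, 60 °C
Reagents that add atoms: none
Why: SN2 alkylation of sodium dimethyl malonate by the primary iodide, with excess malonate to suppress dialkylation; the malonate anion is too weak a base to enolise the ketone.

Step 13
Reactants: 18; 7 (S)-lavandulyl triflate
Product: 19 dimethyl 2-[(2R)-3,3-dimethyl-2,4-bis(3-methylbut-2-en-1-yl)-5-oxohexyl]-2-[(2R)-5-methyl-2-(prop-1-en-2-yl)hex-4-en-1-yl]propanedioate
Conditions: NaH (1.0 equiv), THF, 0 °C; then 7, −40 °C → room temperature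
Reagents that add atoms: none
Why: the more acidic malonate C–H is deprotonated selectively, and the tertiary malonate anion is alkylated by the highly reactive primary triflate at low temperature, where elimination should not compete; the lavandulyl stereocentre is not involved.

Step 14
Reactants: 19
Product: 21 (1R,5S,7R)-8,8-dimethyl-1,7-bis(3-methylbut-2-en-1-yl)-5-[(2R)-5-methyl-2-(prop-1-en-2-yl)hex-4-en-1-yl]bicyclo[3.3.1]nonane-2,4,9-trione (enolised 2,4-diketone), via monocyclic keto ester 20 (not isolated)
Conditions: KOtBu (3.5 equiv), THF (0.01 M), 0 → 40 °C; then cold dilute aqueous HCl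
Reagents that add atoms: none
Why: Proposed new method: the step is a base-mediated double Claisen condensation in which the two α-carbons of the C2 ketone (C1 and C3) acylate the two ester groups of the 2,2-disubstituted malonate centred on C5; the closest known reactions are the Dieckmann condensation of a methyl ketone enolate onto a ring ester that closes ring A of bicyclo[3.3.1]nonane-2,4,9-triones, and the Effenberger cyclisation, in which a malonyl unit bridges the two α-carbons of a cyclohexanone. Under equilibrating conditions the potassium enolate at C1 attacks one ester carbonyl in a 6-(enolexo)-exo-trig closure that forms the C1–C9 bond and ring B (20), and the methyl ketone enolate (C3) of 20 then attacks the remaining, 1,3-diaxially placed ester in a 6-(enolendo)-exo-trig closure (C3–C4) that completes ring A. The first adduct is a non-enolisable β-diketone and should reopen by retro-Claisen cleavage with the liberated methoxide, whereas the bicyclic product is trapped as its potassium 2,4-diketonate, so isomeric first adducts are expected to funnel into 21. C7 is the only fixed stereocentre and controls both new quaternary centres: ring B closes through a chair with the C7 prenyl group equatorial and the acetyl and ester groups axial on the opposite face, which selects one of the two diastereotopic esters at C5 and one face of the C1 enolate, whereas the 7-endo isomer would need a boat. The step needs C1 rather than C3 to attack first; this is secured by ring size, because attack from C3 would close an eight-membered ring, and is helped by the quaternary C8 and C5, which favour the six-membered closure.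

Step 15
Reactants: 21
Product: 22 (1R,5S,7R)-2-methoxy-8,8-dimethyl-1,7-bis(3-methylbut-2-en-1-yl)-5-[(2R)-5-methyl-2-(prop-1-en-2-yl)hex-4-en-1-yl]bicyclo[3.3.1]non-2-ene-4,9-dione
Conditions: HC(OMe)3, p-TsOH (cat.), MeOH, room temperature; chromatography
Reagents that add atoms: trimethyl orthoformate, COC(OC)OC
Why: acid-catalysed enol-ether formation of the enolised 1,3-diketone (a known operation on this ring system) is reversible and is expected to give both regioisomeric vinylogous esters, so 22 is separated and the C4-methoxy isomer is returned to the same conditions.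

Step 16
Reactants: 22; 23 benzoyl chloride
Product: 24 target, (1R,5R,7R)-3-benzoyl-2-methoxy-8,8-dimethyl-1,7-bis(3-methylbut-2-en-1-yl)-5-[(2R)-5-methyl-2-(prop-1-en-2-yl)hex-4-en-1-yl]bicyclo[3.3.1]non-2-ene-4,9-dione
Conditions: lithium 2,2,6,6-tetramethylpiperidide, THF, −78 °C; then 23, −78 °C
Reagents that add atoms: none
Why: with both bridgeheads quaternary the vinylic C3–H is the only acidic site, so α-lithiation of the β-methoxy enone and acylation with benzoyl chloride (known on this ring system) should install the benzoyl group without touching a stereocentre.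

**Compound list**

1 | (4S)-4-benzyloxazolidin-2-one | O=C1OC[C@H](Cc2ccccc2)N1 | starting material
2 | 3-methylbut-2-enoyl chloride | CC(C)=CC(=O)Cl | starting material
3 | (4S)-4-benzyl-3-(3-methylbut-2-enoyl)oxazolidin-2-one | O=C1OC[C@H](Cc2ccccc2)N1C(=O)C=C(C)C | intermediate
4 | 1-bromo-3-methylbut-2-ene (prenyl bromide) | CC(C)=CCBr | starting material
5 | (4S)-4-benzyl-3-[(2S)-5-methyl-2-(prop-1-en-2-yl)hex-4-enoyl]oxazolidin-2-one | O=C1OC[C@H](Cc2ccccc2)N1C(=O)[C@@H](CC=C(C)C)C(C)=C | intermediate
6 | (S)-lavandulol, (2S)-5-methyl-2-(prop-1-en-2-yl)hex-4-en-1-ol | OC[C@@H](CC=C(C)C)C(C)=C | intermediate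
7 | (S)-lavandulyl triflate | O=S(=O)(OC[C@@H](CC=C(C)C)C(C)=C)C(F)(F)F | intermediate
8 | 3,3-dimethylglutaric anhydride | CC1(C)CC(=O)OC(=O)C1 | starting material
9 | 5-methoxy-3,3-dimethyl-5-oxopentanoic acid | COC(=O)CC(C)(C)CC(=O)O | intermediate
10 | methyl 5-[(4S)-4-benzyl-2-oxooxazolidin-3-yl]-3,3-dimethyl-5-oxopentanoate | O=C1OC[C@H](Cc2ccccc2)N1C(=O)CC(C)(C)CC(=O)OC | intermediate
11 | methyl (4S)-5-[(4S)-4-benzyl-2-oxooxazolidin-3-yl]-3,3-dimethyl-4-(3-methylbut-2-en-1-yl)-5-oxopentanoate | O=C1OC[C@H](Cc2ccccc2)N1C(=O)[C@@H](CC=C(C)C)C(C)(C)CC(=O)OC | intermediate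
12 | methyl (4S)-4-(hydroxymethyl)-3,3,7-trimethyloct-6-enoate (not isolated) | COC(=O)CC(C)(C)[C@H](CC=C(C)C)CO | intermediate
13 | (5S)-4,4-dimethyl-5-(3-methylbut-2-en-1-yl)oxan-2-one | O=C1CC(C)(C)[C@H](CC=C(C)C)CO1 | intermediate
14 | (5S)-4,4-dimethyl-3,5-bis(3-methylbut-2-en-1-yl)oxan-2-one (C3 epimers) | O=C1C(CC=C(C)C)C(C)(C)[C@H](CC=C(C)C)CO1 | intermediate
15 | (5S)-5-(hydroxymethyl)-4,4,8-trimethyl-3-(3-methylbut-2-en-1-yl)non-7-en-2-one (C3 epimers) | CC(=O)C(CC=C(C)C)C(C)(C)[C@H](CC=C(C)C)CO | intermediate
16 | (5S)-5-(iodomethyl)-4,4,8-trimethyl-3-(3-methylbut-2-en-1-yl)non-7-en-2-one (C3 epimers) | CC(=O)C(CC=C(C)C)C(C)(C)[C@H](CC=C(C)C)CI | intermediate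
17 | dimethyl malonate | COC(=O)CC(=O)OC | starting material
18 | dimethyl 2-[(2R)-3,3-dimethyl-2,4-bis(3-methylbut-2-en-1-yl)-5-oxohexyl]propanedioate (C4 epimers of the hexyl chain) | CC(=O)C(CC=C(C)C)C(C)(C)[C@H](CC=C(C)C)CC(C(=O)OC)C(=O)OC | intermediate
19 | dimethyl 2-[(2R)-3,3-dimethyl-2,4-bis(3-methylbut-2-en-1-yl)-5-oxohexyl]-2-[(2R)-5-methyl-2-(prop-1-en-2-yl)hex-4-en-1-yl]propanedioate | CC(=O)C(CC=C(C)C)C(C)(C)[C@H](CC=C(C)C)CC(C(=O)OC)(C(=O)OC)C[C@@H](CC=C(C)C)C(C)=C | intermediate
20 | methyl (1R,3R,5R)-3-acetyl-4,4-dimethyl-3,5-bis(3-methylbut-2-en-1-yl)-1-[(2R)-5-methyl-2-(prop-1-en-2-yl)hex-4-en-1-yl]-2-oxocyclohexane-1-carboxylate (not isolated) | C=C(C)[C@H](CC=C(C)C)C[C@@]1(C(=O)OC)C[C@@H](CC=C(C)C)C(C)(C)[C@@](CC=C(C)C)(C1=O)C(C)=O | intermediate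
21 | (1R,5S,7R)-8,8-dimethyl-1,7-bis(3-methylbut-2-en-1-yl)-5-[(2R)-5-methyl-2-(prop-1-en-2-yl)hex-4-en-1-yl]bicyclo[3.3.1]nonane-2,4,9-trione | C=C(C)[C@H](CC=C(C)C)C[C@@]12C[C@@H](CC=C(C)C)C(C)(C)[C@@](CC=C(C)C)(C1=O)C(=O)CC2=O | intermediate
22 | (1R,5S,7R)-2-methoxy-8,8-dimethyl-1,7-bis(3-methylbut-2-en-1-yl)-5-[(2R)-5-methyl-2-(prop-1-en-2-yl)hex-4-en-1-yl]bicyclo[3.3.1]non-2-ene-4,9-dione | C=C(C)[C@H](CC=C(C)C)C[C@@]12C[C@@H](CC=C(C)C)C(C)(C)[C@@](CC=C(C)C)(C1=O)C(OC)=CC2=O | intermediate
23 | benzoyl chloride | O=C(Cl)c1ccccc1 | starting material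
24 | (1R,5R,7R)-3-benzoyl-2-methoxy-8,8-dimethyl-1,7-bis(3-methylbut-2-en-1-yl)-5-[(2R)-5-methyl-2-(prop-1-en-2-yl)hex-4-en-1-yl]bicyclo[3.3.1]non-2-ene-4,9-dione | C=C(C)[C@H](CC=C(C)C)C[C@@]12C[C@@H](CC=C(C)C)C(C)(C)[C@@](CC=C(C)C)(C1=O)C(OC)=C(C(=O)c1ccccc1)C2=O | target

**Step count**

Total: 16 steps. Longest linear sequence: 12 steps (steps 5–16, from 3,3-dimethylglutaric anhydride 8).

**Three steps most likely to fail**

Step 14 (proposed new method). What may go wrong:
- the hindered C1 enolate may attack the neopentyl-type ester too slowly;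
- the kinetically favoured methyl enolate may close an eight-membered ring and stall as a monocyclic diketonate;
- methoxide may cleave the acetyl group from the first adduct by retro-Claisen reaction.

Fallback with known chemistry, setting out from 16 and returning at 22: iodo ketone 16 is cyclised through its kinetic methyl enolate (LiN(iPr)2, THF, −78 → 0 °C, intramolecular alkylation) to (4S)-3,3-dimethyl-2,4-bis(3-methylbut-2-en-1-yl)cyclohexan-1-one F1. This is converted with trimethyl orthoformate and p-TsOH, then thermal loss of methanol, into the less substituted enol ether (4R)-1-methoxy-5,5-dimethyl-4,6-bis(3-methylbut-2-en-1-yl)cyclohex-1-ene F2. Effenberger cyclisation of F2 with malonyl dichloride (Et2O, −20 °C, then aqueous KOH) should give (1R,5S,7R)-8,8-dimethyl-1,7-bis(3-methylbut-2-en-1-yl)bicyclo[3.3.1]nonane-2,4,9-trione F3 with the C7 prenyl group exo. Enol-ether formation as in step 15 and separation give (1R,5S,7R)-2-methoxy-8,8-dimethyl-1,7-bis(3-methylbut-2-en-1-yl)bicyclo[3.3.1]non-2-ene-4,9-dione F4. Bridgehead lithiation of F4 at C5 (LiN(iPr)2, THF, −78 °C) and alkylation with triflate 7 then give 22. In this fallback the C1–C9 bond is no longer formed in a ring closure.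

Step 15. What may go wrong: poor regioselectivity between the two enol oxygens, with methylation preferring the less hindered C4 oxygen, and acid-induced addition to the prenyl alkenes on prolonged equilibration.

Fallback, setting out from 21 and returning at 22: the less hindered C4 oxygen is silylated first (iPr3SiOTf, Et3N, CH2Cl2, −78 °C) to give (1R,5S,7R)-8,8-dimethyl-1,7-bis(3-methylbut-2-en-1-yl)-5-[(2R)-5-methyl-2-(prop-1-en-2-yl)hex-4-en-1-yl]-4-(triisopropylsilyloxy)bicyclo[3.3.1]non-3-ene-2,9-dione F5. Methyl triflate (2,6-di-tert-butyl-4-methylpyridine, CH2Cl2, 0 °C) should then alkylate the remaining carbonyl oxygen at C2, and loss of the silyl group from the resulting dialkoxyallyl cation gives 22. The steric bias that disfavours direct methylation at the C2 oxygen is thus used to direct the silyl group, not the methyl group.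

Step 12. What may go wrong: slow SN2 displacement at the β-branched CH2–I next to the C7 methine and the quaternary C8, with competing elimination or intramolecular O- or C-alkylation by the ketone on heating.

Fallback, setting out from 15 and returning at 18: 15 is oxidised (Dess–Martin periodinane, NaHCO3, CH2Cl2) to the keto aldehyde (2S)-3,3-dimethyl-2,4-bis(3-methylbut-2-en-1-yl)-5-oxohexanal F6. Knoevenagel condensation with 17 (TiCl4, pyridine, THF, 0 °C) gives dimethyl 2-[(2R)-3,3-dimethyl-2,4-bis(3-methylbut-2-en-1-yl)-5-oxohexylidene]propanedioate F7. Conjugate reduction with Hantzsch ester (diethyl 2,6-dimethyl-1,4-dihydropyridine-3,5-dicarboxylate, toluene, 60 °C) gives 18. The C7 stereocentre is α to the aldehyde in F6, so the condensation is run cold and non-basic.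

**Further compounds**

F1 | step 14 | (4S)-3,3-dimethyl-2,4-bis(3-methylbut-2-en-1-yl)cyclohexan-1-one | O=C1CC[C@@H](CC=C(C)C)C(C)(C)C1CC=C(C)C
F2 | step 14 | (4R)-1-methoxy-5,5-dimethyl-4,6-bis(3-methylbut-2-en-1-yl)cyclohex-1-ene | COC1=CC[C@@H](CC=C(C)C)C(C)(C)C1CC=C(C)C
F3 | step 14 | (1R,5S,7R)-8,8-dimethyl-1,7-bis(3-methylbut-2-en-1-yl)bicyclo[3.3.1]nonane-2,4,9-trione | [C@@H]12C[C@@H](CC=C(C)C)C(C)(C)[C@@](CC=C(C)C)(C1=O)C(=O)CC2=O
F4 | step 14 | (1R,5S,7R)-2-methoxy-8,8-dimethyl-1,7-bis(3-methylbut-2-en-1-yl)bicyclo[3.3.1]non-2-ene-4,9-dione | [C@@H]12C[C@@H](CC=C(C)C)C(C)(C)[C@@](CC=C(C)C)(C1=O)C(OC)=CC2=O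
F5 | step 15 | (1R,5S,7R)-8,8-dimethyl-1,7-bis(3-methylbut-2-en-1-yl)-5-[(2R)-5-methyl-2-(prop-1-en-2-yl)hex-4-en-1-yl]-4-(triisopropylsilyloxy)bicyclo[3.3.1]non-3-ene-2,9-dione | C=C(C)[C@H](CC=C(C)C)C[C@@]12C[C@@H](CC=C(C)C)C(C)(C)[C@@](CC=C(C)C)(C1=O)C(=O)C=C2O[Si](C(C)C)(C(C)C)C(C)C
F6 | step 12 | (2S)-3,3-dimethyl-2,4-bis(3-methylbut-2-en-1-yl)-5-oxohexanal | CC(=O)C(CC=C(C)C)C(C)(C)[C@H](CC=C(C)C)C=O
F7 | step 12 | dimethyl 2-[(2R)-3,3-dimethyl-2,4-bis(3-methylbut-2-en-1-yl)-5-oxohexylidene]propanedioate | CC(=O)C(CC=C(C)C)C(C)(C)[C@H](CC=C(C)C)C=C(C(=O)OC)C(=O)OC
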